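**Retrosynthetic overview**
- The target is the fourfold O-debenzylation product of a tetra-O-benzyl dimer. Its C4–C8 bond comes from Lewis-acid ionisation of a 4-alkoxy derivative of the benzylated cis-flavan-3-ol, captured at C8 by a second molecule of the same cis-flavan-3-ol.
- One monomer therefore serves both halves; it comes from cis-selective hydride reduction of the (2R)-5,7-bis(benzyloxy)flavan-3-one.
- Key disconnection: C4–C4a of the flavan-3-one. An α-keto carbene carbon (an α-keto cation equivalent, from an α-diazoketone) is attacked by the electron-rich phloroglucinol ring, so a ketone α-carbon and an arene carbon, both normally nucleophilic, are joined.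
- The diazoketone comes from (R)-2-aryloxy-2-phenylacetic acid, made by Mitsunobu inversion of methyl (S)-mandelate with 3,5-bis(benzyloxy)phenol; this fixes C2 of both units.
- Ring order: rings A and B are bought; ring C of the monomer closes in the key step; the two flavan units are joined last.

Assumption: 3,5-bis(benzyloxy)phenol, methyl (S)-mandelate and TMSCHN2 solution are taken as commercial; compound numbers follow the forward route.

**Route**

Step 1
Reactants: 1 3,5-bis(benzyloxy)phenol; 2 methyl (S)-mandelate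
Product: 3 methyl (2R)-2-[3,5-bis(benzyloxy)phenoxy]-2-phenylacetate
Conditions: PPh3, DIAD, THF, 0 °C to rt
Reagents that add atoms: none
Why: Mitsunobu etherification, in which the phenol displaces the activated benzylic α-hydroxy ester oxygen by SN2 with clean inversion, turning the (S)-carbinol into the (R)-aryl ether that becomes C2 of both flavan units.

Step 2
Reactants: 3 methyl (2R)-2-[3,5-bis(benzyloxy)phenoxy]-2-phenylacetate
Product: 4 (2R)-2-[3,5-bis(benzyloxy)phenoxy]-2-phenylacetic acid
Conditions: LiOH·H2O (1.5 equiv), THF/H2O 3:1, 0 °C; then 1 M HCl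
Reagents that add atoms: lithium hydroxide, [Li+].[OH-] (supplies the new carboxyl oxygen)
Why: Ester saponification (BAc2) of an inductively activated ester is faster at 0 °C than α-deprotonation, and the carboxylate formed is no longer enolisable, so the (R) centre is retained.

Step 3
Reactants: 4 (2R)-2-[3,5-bis(benzyloxy)phenoxy]-2-phenylacetic acid
Product: 6 (3R)-3-[3,5-bis(benzyloxy)phenoxy]-1-diazo-3-phenylpropan-2-one, via mixed isobutyl carbonic anhydride 5 (not isolated)
Conditions: i-BuOCOCl, N-methylmorpholine, THF, -20 °C; then TMSCHN2 (2 equiv), MeCN, 0 °C to rt; aqueous work-up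
Reagents that add atoms: (trimethylsilyl)diazomethane, C[Si](C)(C)C=[N+]=[N-] (adds CHN2); isobutyl chloroformate, CC(C)COC(=O)Cl (its atoms stay only in intermediate 5)
Why: Arndt–Eistert-type acylation of a diazomethane equivalent through a mixed anhydride, the low-temperature weak-base protocol used for racemisation-prone α-substituted acids, which avoids a ketene and leaves the stereocentre untouched while the silyl group is shed as trimethylsilanol on work-up.

Step 4
Reactants: 6 (3R)-3-[3,5-bis(benzyloxy)phenoxy]-1-diazo-3-phenylpropan-2-one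
Product: 7 (2R)-5,7-bis(benzyloxy)-2-phenylchroman-3-one
Conditions: Rh2(OAc)4 (1 mol%), CH2Cl2, rt, slow addition of 6, argon
Reagents that add atoms: none
Why: Rhodium-carbene intramolecular aromatic substitution (formal aromatic C–H insertion), in which loss of N2 gives a catalyst-bound electrophilic α-keto carbene carbon that is attacked by the most nucleophilic ring position (ortho to the ether oxygen and ortho/para to the two benzyloxy groups, the two ortho positions being equivalent), closing six-membered ring C as the 3-ketone without touching C2.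

Step 5
Reactants: 7 (2R)-5,7-bis(benzyloxy)-2-phenylchroman-3-one
Product: 8 (2R,3R)-5,7-bis(benzyloxy)-2-phenylchroman-3-ol (2,3-cis)
Conditions: LiBH(s-Bu)3, LiBr, THF, -78 °C; H2O quench
Reagents that add atoms: none
Why: Substrate-controlled reduction by a bulky hydride, which enters from the face opposite the C2 phenyl and gives the 2,3-cis (3R) alcohol, as in the established flavan-3-one to epi-flavan-3-ol conversion, with no C2 epimerisation at -78 °C.

Step 6
Reactants: 8 (2R,3R)-5,7-bis(benzyloxy)-2-phenylchroman-3-ol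
Product: 9 (2R,3R,4S)-5,7-bis(benzyloxy)-4-(2-ethoxyethoxy)-2-phenylchroman-3-ol
Conditions: DDQ (2 equiv), 2-ethoxyethanol (5 equiv), CH2Cl2, rt
Reagents that add atoms: 2-ethoxyethanol, CCOCCO
Why: DDQ benzylic oxidation, in which hydride abstraction at C4 (the position activated by the ortho/para oxygens of ring A, far more than C2 next to a plain phenyl) gives a stabilised cation that the alcohol traps trans to the 3-OH, the C4 configuration being immaterial because it is ionised again in step 7.

Step 7
Reactants: 9 (2R,3R,4S)-5,7-bis(benzyloxy)-4-(2-ethoxyethoxy)-2-phenylchroman-3-ol; 8 (2R,3R)-5,7-bis(benzyloxy)-2-phenylchroman-3-ol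
Product: 10 (2R,3R,4R)-5,7-bis(benzyloxy)-4-[(2R,3R)-5,7-bis(benzyloxy)-3-hydroxy-2-phenylchroman-8-yl]-2-phenylchroman-3-ol
Conditions: TMSOTf (0.2 equiv), CH2Cl2, -78 °C, 8 in 3-fold excess (surplus recovered)
Reagents that add atoms: none
Why: Lewis-acid-promoted Friedel–Crafts flavan coupling, in which ionisation of the 4-ether gives the C4 benzylic cation and C8 of 8 (the reactive position of 5,7-di-O-benzyl flavans) attacks from the face opposite both the C2 phenyl and the pseudo-axial 3-OH, setting the 3,4-trans (4R) bond, while the excess of 8 suppresses oligomers.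

Step 8
Reactants: 10 (2R,3R,4R)-5,7-bis(benzyloxy)-4-[(2R,3R)-5,7-bis(benzyloxy)-3-hydroxy-2-phenylchroman-8-yl]-2-phenylchroman-3-ol
Product: 11 (2R,3R,4R)-2-phenyl-4-[(2R,3R)-3,5,7-trihydroxy-2-phenylchroman-8-yl]chroman-3,5,7-triol (target)
Conditions: H2 (1 atm), Pd(OH)2/C, THF/MeOH/H2O 20:1:1, rt
Reagents that add atoms: none
Why: Catalytic hydrogenolysis of the four aryl benzyl ethers under neutral conditions, which as in the catechin series leaves the ring C benzylic C–O bond, the interflavan bond and all five stereocentres untouched.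

**Compound list**
1 | 3,5-bis(benzyloxy)phenol | Oc1cc(OCc2ccccc2)cc(OCc2ccccc2)c1 | starting material
2 | methyl (S)-mandelate | COC(=O)[C@@H](O)c1ccccc1 | starting material
3 | methyl (2R)-2-[3,5-bis(benzyloxy)phenoxy]-2-phenylacetate | COC(=O)[C@H](Oc1cc(OCc2ccccc2)cc(OCc2ccccc2)c1)c1ccccc1 | intermediate
4 | (2R)-2-[3,5-bis(benzyloxy)phenoxy]-2-phenylacetic acid | OC(=O)[C@H](Oc1cc(OCc2ccccc2)cc(OCc2ccccc2)c1)c1ccccc1 | intermediate
5 | (2R)-2-[3,5-bis(benzyloxy)phenoxy]-2-phenylacetic isobutyl carbonic anhydride | CC(C)COC(=O)OC(=O)[C@H](Oc1cc(OCc2ccccc2)cc(OCc2ccccc2)c1)c1ccccc1 | intermediate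
6 | (3R)-3-[3,5-bis(benzyloxy)phenoxy]-1-diazo-3-phenylpropan-2-one | [N-]=[N+]=CC(=O)[C@H](Oc1cc(OCc2ccccc2)cc(OCc2ccccc2)c1)c1ccccc1 | intermediate
7 | (2R)-5,7-bis(benzyloxy)-2-phenylchroman-3-one | O=C1Cc2c(OCc3ccccc3)cc(OCc3ccccc3)cc2O[C@@H]1c1ccccc1 | intermediate
8 | (2R,3R)-5,7-bis(benzyloxy)-2-phenylchroman-3-ol | c1ccc(cc1)COc1cc(OCc2ccccc2)c2c(c1)O[C@H](c1ccccc1)[C@H](O)C2 | intermediate
9 | (2R,3R,4S)-5,7-bis(benzyloxy)-4-(2-ethoxyethoxy)-2-phenylchroman-3-ol | c1ccc(cc1)COc1cc(OCc2ccccc2)c2c(c1)O[C@H](c1ccccc1)[C@H](O)[C@H]2OCCOCC | intermediate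
10 | (2R,3R,4R)-5,7-bis(benzyloxy)-4-[(2R,3R)-5,7-bis(benzyloxy)-3-hydroxy-2-phenylchroman-8-yl]-2-phenylchroman-3-ol | c1ccc(cc1)COc1cc(OCc2ccccc2)c2c(c1)O[C@H](c1ccccc1)[C@H](O)[C@H]2c1c(OCc2ccccc2)cc(OCc2ccccc2)c2c1O[C@H](c1ccccc1)[C@H](O)C2 | intermediate
11 | (2R,3R,4R)-2-phenyl-4-[(2R,3R)-3,5,7-trihydroxy-2-phenylchroman-8-yl]chroman-3,5,7-triol | Oc1cc(O)c2c(c1)O[C@H](c1ccccc1)[C@H](O)[C@H]2c1c(O)cc(O)c2c1O[C@H](c1ccccc1)[C@H](O)C2 | target

**Totals**
Total step count: 8. Longest linear sequence: 8 (1 → 3 → 4 → 6 → 7 → 8 → 9 → 10 → 11; compound 8 is used twice).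

**Three steps most likely to fail**

First risk: step 4, the carbene ring closure. The carbene may instead give a cycloheptatriene by arene cyclopropanation and ring expansion, attack the C2 phenyl to give an indan-2-one, or form an oxonium ylide with a benzyloxy oxygen. The fallback sets out from 6 and comes back at 7. Aqueous HBr in Et2O at 0 °C converts 6, with loss of N2, into (3R)-1-bromo-3-[3,5-bis(benzyloxy)phenoxy]-3-phenylpropan-2-one F1. This bromomethyl ketone F1 is then closed onto the same ring position by silver-assisted intramolecular Friedel–Crafts alkylation (AgOTf, 2,6-di-tert-butylpyridine, CH2Cl2, 0 °C to rt) to give 7. The hindered base takes up the acid released, so that acid-catalysed attack of the ring on the carbonyl (cyclodehydration to a benzofuran) is held back. The mechanism is ionic, so the carbene side reactions cannot occur.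

Second risk: step 2, loss of optical purity at the α-aryloxy-α-phenyl centre during hydrolysis (the same centre is at risk in step 3). The fallback sets out from 7 of eroded enantiomeric purity and comes back at 8, replacing step 5. H-2 of the ketone is flanked by carbonyl, phenyl and ring oxygen, so KOt-Bu equilibrates 7 with its enantiomer (2S)-5,7-bis(benzyloxy)-2-phenylchroman-3-one F2. Asymmetric hydrogenation under dynamic kinetic resolution (RuCl2[(S)-xylbinap][(S)-daipen], KOt-Bu, H2 10 atm, i-PrOH) then funnels both 7 and F2 into the cis alcohol 8. The ligand antipode that gives the (2R,3R) product must be found by screening both. C2 and C3 are then set together by the catalyst rather than by the chiral pool.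

Third risk: step 7, the interflavan coupling (self-condensation of 9, oligomers, some 4→6 isomer). The fallback sets out from 8 and comes back at 11. NBS in CH2Cl2 at -78 °C brominates C8 of 8 selectively to give (2R,3R)-5,7-bis(benzyloxy)-8-bromo-2-phenylchroman-3-ol F3. DDQ and 2-ethoxyethanol, as in step 6, then give (2R,3R,4S)-5,7-bis(benzyloxy)-8-bromo-4-(2-ethoxyethoxy)-2-phenylchroman-3-ol F4, whose C8 is blocked by bromine so that it can act only as the electrophile. Near-equimolar coupling of F4 with 8 (TMSOTf, CH2Cl2, -78 °C) gives (2R,3R,4S)-5,7-bis(benzyloxy)-4-[(2R,3R)-5,7-bis(benzyloxy)-3-hydroxy-2-phenylchroman-8-yl]-8-bromo-2-phenylchroman-3-ol F5. Its geometry is the same as in 10; the C4 descriptor changes only because bromine alters the priorities. H2, Pd(OH)2/C and Et3N finally remove the bromine and the four benzyl groups of F5 in one operation to give 11.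

**Further compounds**
F1 | step 4 | (3R)-1-bromo-3-[3,5-bis(benzyloxy)phenoxy]-3-phenylpropan-2-one | BrCC(=O)[C@H](Oc1cc(OCc2ccccc2)cc(OCc2ccccc2)c1)c1ccccc1
F2 | step 2 | (2S)-5,7-bis(benzyloxy)-2-phenylchroman-3-one | O=C1Cc2c(OCc3ccccc3)cc(OCc3ccccc3)cc2O[C@H]1c1ccccc1
F3 | step 7 | (2R,3R)-5,7-bis(benzyloxy)-8-bromo-2-phenylchroman-3-ol | c1ccc(cc1)COc1cc(OCc2ccccc2)c2c(c1Br)O[C@H](c1ccccc1)[C@H](O)C2
F4 | step 7 | (2R,3R,4S)-5,7-bis(benzyloxy)-8-bromo-4-(2-ethoxyethoxy)-2-phenylchroman-3-ol | c1ccc(cc1)COc1cc(OCc2ccccc2)c2c(c1Br)O[C@H](c1ccccc1)[C@H](O)[C@H]2OCCOCC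
F5 | step 7 | (2R,3R,4S)-5,7-bis(benzyloxy)-4-[(2R,3R)-5,7-bis(benzyloxy)-3-hydroxy-2-phenylchroman-8-yl]-8-bromo-2-phenylchroman-3-ol | c1ccc(cc1)COc1cc(OCc2ccccc2)c2c(c1Br)O[C@H](c1ccccc1)[C@H](O)[C@H]2c1c(OCc2ccccc2)cc(OCc2ccccc2)c2c1O[C@H](c1ccccc1)[C@H](O)C2
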